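**Retrosynthetic overview**
1. Target 15 ← spiro-diketone acetate 11: the senecioate (O-acylation) and the C1 carbinol (ketone reduction) are installed last.
2. Key disconnection C5–C10: 11 ← 9, a base-triggered spirocyclisation in which C5 of a delocalised 1,5-diketone anion opens a trans-epoxy ketone at C10 and releases the C9 oxygen (acetylated in the same flask).
3. Enabling feature: the spiro atom C5 is both α to the C1 carbonyl of the five-membered ring and γ to the C6=C7–C8=O enone of the six-membered ring (a vinylogous 1,3-diketone C–H); C9–O and C10–C5 are anti (9-OAc and 10-CH3 trans-diequatorial), the retron of an epoxide opened with inversion at C10.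
4. 9 ← 3 + 6 by aldol addition and oxidative 1,3-transposition. 3 (C1–C6, the C6 methyl, the isopropenyl group and the C3 centre) comes from limonene-derived diol 1 by glycol cleavage and aldol ring contraction; 6 comes from pent-3-en-2-ol by Sharpless kinetic resolution and oxidation.
5. Ring order: cyclopentane first (chiral pool), cyclohexenone second (key step).

Key step: step 7

Remark: locants C1–C10 are those of the spiro[4.5]decane skeleton of the target (C1 CH–O-senecioyl, C3 CH–isopropenyl, C5 spiro atom, C6=C7 ring alkene, C8 ketone, C9 CH–OAc, C10 CH–CH3) and are used for all intermediates.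
Remark: 8 (carbinol carbon, future C6), 9 (C5=C6 geometry) and 12 (C8 carbinol) are carried as mixtures at one stereo-element that a later step erases; their SMILES leave only that element open.

Step 1
Reactants: 1 (1S,2S,4R)-1-methyl-4-(prop-1-en-2-yl)cyclohexane-1,2-diol
Product: 2 (3R)-6-oxo-3-(prop-1-en-2-yl)heptanal
Conditions: NaIO4, THF/H2O, 0 °C to rt
Reagents that add atoms: none
Why: Malaprade glycol cleavage through the cyclic periodate ester opens the ring between the two carbinol carbons and does not touch the isopropenyl-bearing centre (future C3).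

Step 2
Reactants: 2 (3R)-6-oxo-3-(prop-1-en-2-yl)heptanal
Product: 3 1-[(4S)-4-(prop-1-en-2-yl)cyclopent-1-en-1-yl]ethan-1-one
Conditions: KOH (aq), Et2O, 0 °C to rt
Reagents that add atoms: none
Why: intramolecular aldol condensation (5-exo-trig): under hydroxide the ketone enolate at the CH2 should attack the more electrophilic aldehyde and lose water (E1cB) to the conjugated acetylcyclopentene; the stereocentre is untouched and its descriptor changes only through the priority rules.

Step 3
Reactants: 4 rac-(E)-pent-3-en-2-ol
Product: 5 (2R,3R,4R)-3,4-epoxypentan-2-ol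
Conditions: Ti(O-i-Pr)4 (10 mol%), D-(−)-diisopropyl tartrate (15 mol%), t-BuOOH (0.5 equiv), 4 Å MS, CH2Cl2, −20 °C; separation from unreacted (S)-4
Reagents that add atoms: tert-butyl hydroperoxide, CC(C)(C)OO
Why: Sharpless kinetic resolution (Katsuki–Sharpless epoxidation): with the D-(−)-tartrate the (R)-alcohol is the fast-reacting enantiomer and should give the erythro epoxy alcohol, so both oxirane centres are set by the reagent while (S)-4 stays behind.

Step 4
Reactants: 5 (2R,3R,4R)-3,4-epoxypentan-2-ol
Product: 6 (3S,4R)-3,4-epoxypentan-2-one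
Conditions: Dess–Martin periodinane, pyridine, CH2Cl2, 0 °C to rt
Reagents that add atoms: none
Why: Dess–Martin oxidation of the secondary alcohol under buffered conditions leaves the oxirane and its two centres intact (the C3 descriptor changes from R to S only because its neighbour becomes a carbonyl).

Step 5
Reactants: 6 (3S,4R)-3,4-epoxypentan-2-one; 3 1-[(4S)-4-(prop-1-en-2-yl)cyclopent-1-en-1-yl]ethan-1-one
Product: 8 3-hydroxy-1-[(2S,3R)-3-methyloxiran-2-yl]-3-[(4S)-4-(prop-1-en-2-yl)cyclopent-1-en-1-yl]butan-1-one (both carbinol epimers), via lithium enolate 7 (not isolated)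
Conditions: LiN(i-Pr)2, THF, −78 °C; then 3, −78 °C; aq. NH4Cl at −78 °C
Reagents that add atoms: none
Why: aldol addition: kinetic deprotonation of the methyl group and 1,2-addition of the lithium enolate to the enone carbonyl at low temperature; the new carbinol centre should form unselectively, which is harmless because step 6 destroys it.

Step 6
Reactants: 8 3-hydroxy-1-[(2S,3R)-3-methyloxiran-2-yl]-3-[(4S)-4-(prop-1-en-2-yl)cyclopent-1-en-1-yl]butan-1-one
Product: 9 (4R)-2-{4-[(2S,3R)-3-methyloxiran-2-yl]-4-oxobutan-2-ylidene}-4-(prop-1-en-2-yl)cyclopentan-1-one (E/Z mixture)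
Conditions: pyridinium chlorochromate [C5H5NH][CrO3Cl], 4 Å MS, CH2Cl2, rt
Reagents that add atoms: none
Why: Babler–Dauben oxidative transposition: the chromate ester of the tertiary allylic alcohol should undergo a [3,3]-shift to the ring carbon (C1) and be oxidised there, giving the cyclopentanone with the double bond moved to C5=C6; its geometry is of no consequence.

Step 7
Reactants: 9 (4R)-2-{4-[(2S,3R)-3-methyloxiran-2-yl]-4-oxobutan-2-ylidene}-4-(prop-1-en-2-yl)cyclopentan-1-one
Product: 11 (3R,5S,9S,10R)-9-acetoxy-6,10-dimethyl-3-(prop-1-en-2-yl)spiro[4.5]dec-6-ene-1,8-dione, via hydroxy diketone 10 (not isolated)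
Conditions: Cs2CO3 (0.3 equiv), MeCN (degassed, dilute), 50 °C; then pyridine, Ac2O, DMAP (cat.), 0 °C to rt
Reagents that add atoms: acetic anhydride, CC(=O)OC(C)=O
Why: Proposed new method: Cs2CO3 removes a C7 proton (α to the C8 ketone, vinylogously α to the C1 ketone) to give a delocalised vinylogous 1,3-diketonate whose central carbon C5 opens the oxirane at C10 by intramolecular SN2 attack, and the C9 alkoxide so released turns the base over and is acetylated in the same flask. The closest known reaction types are the intramolecular C-alkylation of stabilised enolates and nitrile anions by epoxides (Stork epoxynitrile cyclisation) and the 6-endo ring closure that ends double Michael [5+1] annulations of cross-conjugated ketones; new is the combination of a vinylogous donor with the β-carbon of an α,β-epoxy ketone to make a spiro quaternary centre. The cyclohexenone ring closes in a 6-(enolendo) mode at the distal oxirane carbon (6-endo epoxide opening, the breaking C10–O bond lying outside the new ring), because attack at C9 would be a 5-(enolendo)-exo-tet closure that the planar C5–C6–C7–C8 array cannot reach and O-alkylation would need a four- or eight-membered ring. C10 is set by inversion and C9 by retention of the (3S,4R)-oxirane, which leaves the C9 oxygen and the C10 methyl trans-diequatorial. C5 is set by the half-chair transition state, in which the C10 methyl has to point away from the ring CH2 (C4) and the free caesium dienolate keeps its sickle shape with the two oxygens far apart; only attack on the C5 face anti to the C3 isopropenyl group meets both demands, so the reagent-derived oxirane and the resident centre are matched. The step thus needs C10-over-C9 and C-over-O regioselectivity and one C5 face, secured by the enolendo geometry, by ring size and by relay of the oxirane configuration through the cyclic transition state.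

Step 8
Reactants: 11 (3R,5S,9S,10R)-9-acetoxy-6,10-dimethyl-3-(prop-1-en-2-yl)spiro[4.5]dec-6-ene-1,8-dione
Product: 12 (1S,3R,5S,9S,10R)-9-acetoxy-6,10-dimethyl-3-(prop-1-en-2-yl)spiro[4.5]dec-6-ene-1,8-diol (C8 epimers)
Conditions: (R)-2-methyl-CBS-oxazaborolidine (1 equiv), catecholborane (3 equiv), toluene/CH2Cl2, −40 to −10 °C; pH 7 buffer
Reagents that add atoms: none
Why: Corey–Bakshi–Shibata reduction: at C1 the quaternary spiro carbon acts as the large and the C2 methylene as the small substituent, so the (R)-catalyst should deliver hydride from the C6 side (anti to the C10 methyl, also the more open face) and give the (1S)-alcohol; catecholborane spares the isopropenyl group, and the C8 carbonyl is reduced too, to a carbinol whose configuration does not matter.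

Step 9
Reactants: 12 (1S,3R,5S,9S,10R)-9-acetoxy-6,10-dimethyl-3-(prop-1-en-2-yl)spiro[4.5]dec-6-ene-1,8-diol
Product: 13 (1S,3R,5S,9S,10R)-9-acetoxy-1-hydroxy-6,10-dimethyl-3-(prop-1-en-2-yl)spiro[4.5]dec-6-en-8-one
Conditions: MnO2 (activated), CH2Cl2, rt
Reagents that add atoms: none
Why: chemoselective oxidation of the allylic alcohol by manganese dioxide should restore the C8 enone from both C8 epimers while the saturated C1 carbinol and the acetate do not react.

Step 10
Reactants: 13 (1S,3R,5S,9S,10R)-9-acetoxy-1-hydroxy-6,10-dimethyl-3-(prop-1-en-2-yl)spiro[4.5]dec-6-en-8-one; 14 3-methylbut-2-enoyl chloride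
Product: 15 (1S,3R,5S,9S,10R)-9-acetoxy-6,10-dimethyl-8-oxo-3-(prop-1-en-2-yl)spiro[4.5]dec-6-en-1-yl 3-methylbut-2-enoate (CNP0218315.1)
Conditions: pyridine, DMAP, CH2Cl2, 0 °C to rt
Reagents that add atoms: none
Why: DMAP-catalysed O-acylation of the hindered secondary alcohol with retention at C1; pyridine in place of a trialkylamine should avoid vinylketene formation and deconjugation of the senecioyl group.

**Compound list**
1 | (1S,2S,4R)-1-methyl-4-(prop-1-en-2-yl)cyclohexane-1,2-diol, (+)-limonene-1,2-diol | C=C(C)[C@@H]1CC[C@](C)(O)[C@@H](O)C1 | starting material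
2 | (3R)-6-oxo-3-(prop-1-en-2-yl)heptanal | C=C(C)[C@H](CCC(C)=O)CC=O | intermediate
3 | 1-[(4S)-4-(prop-1-en-2-yl)cyclopent-1-en-1-yl]ethan-1-one | CC(=O)C1=CC[C@H](C(C)=C)C1 | intermediate
4 | rac-(E)-pent-3-en-2-ol | C/C=C/C(C)O | starting material
5 | (2R,3R,4R)-3,4-epoxypentan-2-ol | C[C@@H](O)[C@H]1O[C@@H]1C | intermediate
6 | (3S,4R)-3,4-epoxypentan-2-one | CC(=O)[C@H]1O[C@@H]1C | intermediate
7 | lithium 1-[(2S,3R)-3-methyloxiran-2-yl]ethen-1-olate | [Li+].[O-]C(=C)[C@H]1O[C@@H]1C | intermediate (not isolated)
8 | 3-hydroxy-1-[(2S,3R)-3-methyloxiran-2-yl]-3-[(4S)-4-(prop-1-en-2-yl)cyclopent-1-en-1-yl]butan-1-one, both carbinol epimers | C=C(C)[C@H]1CC=C(C1)C(C)(O)CC(=O)[C@H]2O[C@@H]2C | intermediate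
9 | (4R)-2-{4-[(2S,3R)-3-methyloxiran-2-yl]-4-oxobutan-2-ylidene}-4-(prop-1-en-2-yl)cyclopentan-1-one, E/Z mixture | C=C(C)[C@H]1CC(=O)C(C1)=C(C)CC(=O)[C@H]2O[C@@H]2C | intermediate
10 | (3R,5S,9S,10R)-9-hydroxy-6,10-dimethyl-3-(prop-1-en-2-yl)spiro[4.5]dec-6-ene-1,8-dione | C=C(C)[C@H]1CC(=O)[C@]2(C1)C(C)=CC(=O)[C@@H](O)[C@@H]2C | intermediate (not isolated)
11 | (3R,5S,9S,10R)-9-acetoxy-6,10-dimethyl-3-(prop-1-en-2-yl)spiro[4.5]dec-6-ene-1,8-dione | C=C(C)[C@H]1CC(=O)[C@]2(C1)C(C)=CC(=O)[C@@H](OC(C)=O)[C@@H]2C | intermediate
12 | (1S,3R,5S,9S,10R)-9-acetoxy-6,10-dimethyl-3-(prop-1-en-2-yl)spiro[4.5]dec-6-ene-1,8-diol, C8 epimers | C=C(C)[C@H]1C[C@H](O)[C@]2(C1)C(C)=CC(O)[C@@H](OC(C)=O)[C@@H]2C | intermediate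
13 | (1S,3R,5S,9S,10R)-9-acetoxy-1-hydroxy-6,10-dimethyl-3-(prop-1-en-2-yl)spiro[4.5]dec-6-en-8-one | C=C(C)[C@H]1C[C@H](O)[C@]2(C1)C(C)=CC(=O)[C@@H](OC(C)=O)[C@@H]2C | intermediate
14 | 3-methylbut-2-enoyl chloride (senecioyl chloride) | CC(C)=CC(Cl)=O | starting material
15 | (1S,3R,5S,9S,10R)-9-acetoxy-6,10-dimethyl-8-oxo-3-(prop-1-en-2-yl)spiro[4.5]dec-6-en-1-yl 3-methylbut-2-enoate | C=C(C)[C@H]1C[C@H](OC(=O)C=C(C)C)[C@]2(C1)C(C)=CC(=O)[C@@H](OC(C)=O)[C@@H]2C | target

**Step count and risks**
Total step count: 10. Longest linear sequence: 8 steps (steps 1, 2, 5, 6, 7, 8, 9, 10 from 1; the branch from 4 through steps 3 and 4 is equally long).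

Step 7 (the proposed new method) is the main risk. The delocalised anion may be too weak a nucleophile to open a secondary oxirane carbon while building a quaternary centre, so that no ring closes or the epoxy ketone rearranges under base. The C5 face may also be discriminated poorly. The fallback uses known conjugate-addition chemistry and brings in the C9 oxygen afterwards. It sets out from 3. Aldol addition of the kinetic lithium enolate of commercial (E)-pent-3-en-2-one (LiN(i-Pr)2, THF, −78 °C) should give the hydroxy dienone (E)-6-hydroxy-6-[(4S)-4-(prop-1-en-2-yl)cyclopent-1-en-1-yl]hept-2-en-4-one F1. Babler–Dauben oxidation as in step 6 should give the alkylidene-cyclopentanone (4R)-2-[(E)-4-oxohept-5-en-2-ylidene]-4-(prop-1-en-2-yl)cyclopentan-1-one F2. DBU in MeCN should close the ring by 6-endo intramolecular Michael addition of C5 to the crotonyl β-carbon (the ring-closing half of a double Michael annulation), giving the spiro-diketone (3R,5S,10S)-6,10-dimethyl-3-(prop-1-en-2-yl)spiro[4.5]dec-6-ene-1,8-dione F3. α′-Acetoxylation of the enone with Mn(OAc)3 (benzene, reflux), anti to the C10 methyl, should then give 11, where the route is rejoined.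

Step 6 is the second risk. Ionisation of the tertiary β-hydroxy ketone and loss of water to the cross-conjugated trienone, or retro-aldol cleavage, may outrun the [3,3]-chromate shift. The fallback avoids the tertiary carbinol and makes the C6–C7 bond by addition–elimination. It sets out from 3. Alkaline H2O2 (NaOH, MeOH, 0 °C; Weitz–Scheffer epoxidation) should give the epoxy ketone 1-[(3S)-3-(prop-1-en-2-yl)-6-oxabicyclo[3.1.0]hexan-1-yl]ethan-1-one F4 (either oxirane face serves). Isomerisation with Pd(PPh3)4 and 1,2-bis(diphenylphosphino)ethane in toluene at 100 °C should give the β-diketone (4R)-2-acetyl-4-(prop-1-en-2-yl)cyclopentan-1-one F5. Oxalyl chloride (cat. DMF, CH2Cl2) should convert its exocyclic enol into the β-chloro enone (4R)-2-(1-chloroethylidene)-4-(prop-1-en-2-yl)cyclopentan-1-one F6. Two equivalents of lithium enolate 7 (THF, −78 °C) should then replace chloride by addition–elimination and give 9, where the route is rejoined. This fallback also bypasses step 5.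

Step 8 is the third risk. Hydroboration of the isopropenyl group, sluggish reduction of the hindered C1 carbonyl, migration of the acetyl group from O9 to the new hydroxyl at C8, or weak facial control at C1 may spoil the double reduction. The fallback replaces hydride reagent control by biocatalysis and sets out from 11. An NADPH-dependent ketoreductase (alcohol dehydrogenase class; glucose and glucose dehydrogenase for cofactor recycling, phosphate buffer pH 7 with 10% DMSO, 30 °C), chosen from a screening panel for (S)-selective reduction of 2,2-disubstituted cyclopentanones, should reduce only the saturated C1 ketone and leave the conjugated C8 ketone, the esters and the alkenes. This gives 13 directly, where the route is rejoined, and step 9 falls away.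

**Further compounds**
F1 | step 7 | (E)-6-hydroxy-6-[(4S)-4-(prop-1-en-2-yl)cyclopent-1-en-1-yl]hept-2-en-4-one, both carbinol epimers | C=C(C)[C@H]1CC=C(C1)C(C)(O)CC(=O)/C=C/C
F2 | step 7 | (4R)-2-[(E)-4-oxohept-5-en-2-ylidene]-4-(prop-1-en-2-yl)cyclopentan-1-one, ylidene E/Z mixture | C=C(C)[C@H]1CC(=O)C(C1)=C(C)CC(=O)/C=C/C
F3 | step 7 | (3R,5S,10S)-6,10-dimethyl-3-(prop-1-en-2-yl)spiro[4.5]dec-6-ene-1,8-dione | C=C(C)[C@H]1CC(=O)[C@]2(C1)C(C)=CC(=O)C[C@@H]2C
F4 | step 6 | 1-[(3S)-3-(prop-1-en-2-yl)-6-oxabicyclo[3.1.0]hexan-1-yl]ethan-1-one, oxirane face open | C=C(C)[C@H]1CC2OC2(C1)C(C)=O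
F5 | step 6 | (4R)-2-acetyl-4-(prop-1-en-2-yl)cyclopentan-1-one, keto–enol mixture | C=C(C)[C@H]1CC(=O)C(C1)C(C)=O
F6 | step 6 | (4R)-2-(1-chloroethylidene)-4-(prop-1-en-2-yl)cyclopentan-1-one | C=C(C)[C@H]1CC(=O)C(C1)=C(C)Cl
F0 | step 8 | none | none
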